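**Retrosynthetic overview**
1. The aryl–alkenyl C–C bond is made last. A Pd-catalysed three-component syn-arylmethylation of the terminal alkyne of (S)-2-allyl-4-ethynyl-4,5-dimethoxycyclohexa-2,5-dienone with 4-iodo-1,2-dimethoxybenzene and SnMe4 joins the two halves, brings in the vinylic methyl group and sets the E-trisubstituted styrene in one operation.
2. Enabling feature: the H–C≡C unit sits on the fully substituted, methoxy-bearing ring carbon C4 of the cyclohexa-2,5-dienone (flanked by ring sp2 carbons C3 and C5). Aryl is therefore steered to the terminal alkyne carbon, the alkenyl–Pd has no β-hydrogen and waits for methyl transfer, and no bond to C4 is touched.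
3. The C4 stereocentre is set with a temporary norbornene ring: enantioselective Diels–Alder reaction of 2-allyl-5-methoxy-1,4-benzoquinone with cyclopentadiene at the allyl-bearing C=C, convex-face ethynylation of the ketone next to C–OMe, O-methylation, then retro-Diels–Alder.
4. The quinone comes from 3,4-dimethoxyphenol by O-allylation, Claisen rearrangement and oxidative demethylation.
5. Ring order: the six-membered carbocycle is the arene of the phenol throughout (dearomatised at the quinone stage). The bicyclo[2.2.1]heptene ring is closed in step 4 and opened again in step 7. The key step closes no ring.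

Key step: step 8

Assumption: the (R)-configured oxazaborolidinium catalyst of step 4 is taken to deliver adduct 6 as drawn, following the usual facial model for quinones; if the sense were opposite, the (S)-catalyst would be used and nothing else changes.

**Step 1**
Reactants: 1 3,4-dimethoxyphenol
Product: 2 4-(allyloxy)-1,2-dimethoxybenzene
Conditions: allyl bromide, K2CO3, acetone, reflux
Reagents that add atoms: allyl bromide, C=CCBr
Why: Williamson ether synthesis; the phenoxide is the only nucleophile and the primary allylic bromide reacts by SN2.

**Step 2**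
Reactants: 2 4-(allyloxy)-1,2-dimethoxybenzene
Product: 3 2-allyl-4,5-dimethoxyphenol
Conditions: N,N-diethylaniline, 200 °C, sealed tube
Reagents that add atoms: none
Why: aromatic Claisen rearrangement ([3,3]) followed by tautomerisation; the allyl group should go mainly to the free ortho position that is not squeezed between two oxygen substituents.

**Step 3**
Reactants: 3 2-allyl-4,5-dimethoxyphenol
Product: 4 2-allyl-5-methoxy-1,4-benzoquinone
Conditions: PhI(OAc)2, MeCN–H2O (2:1), 0 °C
Reagents that add atoms: water, O
Why: hypervalent-iodine oxidative demethylation of a p-methoxyphenol; water adds at the para carbon that carries OMe and methanol is lost, leaving the allyl group and the second methoxy group untouched.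

**Step 4**
Reactants: 4 2-allyl-5-methoxy-1,4-benzoquinone; 5 cyclopenta-1,3-diene
Product: 6 (1S,4R,4aS,8aR)-4a-allyl-7-methoxy-1,4,4a,8a-tetrahydro-1,4-methanonaphthalene-5,8-dione (endo adduct)
Conditions: (R)-diphenylprolinol-derived B-(o-tolyl)oxazaborolidine (10 mol %), Tf2NH (9 mol %), CH2Cl2, −78 °C
Reagents that add atoms: none
Why: catalytic enantioselective Diels–Alder reaction at the allyl-substituted C=C (the methoxy-bearing C=C is a deactivated vinylogous ester); cis ring fusion follows from suprafacial addition, endo orientation from secondary orbital overlap, and the absolute sense of all four new stereocentres from the chiral boron Lewis acid bound to a quinone carbonyl, which screens one face of the dienophile.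

**Step 5**
Reactants: 6 endo adduct
Product: 7 (1S,4R,4aS,8S,8aR)-4a-allyl-8-ethynyl-8-hydroxy-7-methoxy-4,4a,8,8a-tetrahydro-1,4-methanonaphthalen-5(1H)-one
Conditions: HC≡CMgBr, THF, −78 → −20 °C; aq. NH4Cl
Reagents that add atoms: ethynylmagnesium bromide, C#C[Mg]Br
Why: 1,2-addition of an alkynyl Grignard reagent to the more electrophilic ketone (next to the C–OMe carbon; the other carbonyl is a vinylogous ester beside a quaternary carbon), from the convex face of the cis-fused endo adduct (syn to the ring-fusion hydrogen, away from the norbornene C=C), which sets the carbinol centre relative to the ring fusion.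

**Step 6**
Reactants: 7 tertiary propargylic alcohol
Product: 8 (1S,4R,4aS,8S,8aR)-4a-allyl-8-ethynyl-7,8-dimethoxy-4,4a,8,8a-tetrahydro-1,4-methanonaphthalen-5(1H)-one
Conditions: KHMDS (1.05 equiv), THF, −78 °C; MeI, −78 → 0 °C
Reagents that add atoms: iodomethane, CI
Why: Williamson O-methylation of the tertiary alkoxide; the remaining ketone has no enolisable α-hydrogen and one equivalent of base leaves the alkyne C–H alone, so no stereocentre is affected.

**Step 7**
Reactants: 8 methyl ether adduct
Product: 9 (S)-2-allyl-4-ethynyl-4,5-dimethoxycyclohexa-2,5-dien-1-one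
Conditions: flash vacuum pyrolysis, 480 °C, 0.05 mbar, cold trap
Reagents that add atoms: none
Why: retro-Diels–Alder reaction driven by loss of cyclopentadiene and formation of the cross-conjugated dienone; the two ring-fusion centres become sp2, and the quaternary C4 takes no part in bond breaking and keeps its configuration.

**Step 8**
Reactants: 9 (S)-2-allyl-4-ethynyl-4,5-dimethoxycyclohexa-2,5-dien-1-one; 10 4-iodo-1,2-dimethoxybenzene (1.5 equiv)
Product: 11 (S)-2-allyl-4-[(E)-1-(3,4-dimethoxyphenyl)prop-1-en-2-yl]-4,5-dimethoxycyclohexa-2,5-dien-1-one
Conditions: Pd2(dba)3 (2.5 mol %), AsPh3 (10 mol %), SnMe4 (2.5 equiv), DMF, 60 °C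
Reagents that add atoms: tetramethylstannane, C[Sn](C)(C)C
Why: Proposed new method: Pd(0) inserts into the C–I bond of 10, the aryl–Pd adds syn across the terminal alkyne of 9 with aryl on the terminal carbon and Pd on the carbon next to C4, and the resulting β-hydrogen-free alkenyl–Pd iodide takes a methyl group from SnMe4 (Stille-type transmetalation) and reductively eliminates. The closest known reaction type is the Pd-catalysed three-component syn-arylmethylation (carbopalladation then cross-coupling termination) of internal alkynes, together with the aryl-to-remote-carbon regiochemistry of Pd hydroarylation of tertiary propargylic alcohols; it is extended here to a terminal propargylic ether. No ring is closed and no stereocentre is created: C4 is not touched, and the E geometry (aryl cis to methyl) follows from syn insertion with retention in transmetalation and reductive elimination. The step needs regioselectivity in the insertion, which the fully substituted C4 beside the alkyne should secure. It also needs chemoselectivity for the alkyne over the allyl and dienone alkenes and over direct aryl–methyl coupling, which rests on the faster insertion of alkynes, the trisubstituted and hindered dienone C=C bonds, and the slow methyl transfer from tin. The base-free medium should shut off the alkynyl–Pd (Sonogashira) pathway and spare the base-sensitive quinol ether.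

**Compound list**
1 | 3,4-dimethoxyphenol | COc1ccc(O)cc1OC | starting material
2 | 4-(allyloxy)-1,2-dimethoxybenzene | C=CCOc1ccc(OC)c(OC)c1 | intermediate
3 | 2-allyl-4,5-dimethoxyphenol | C=CCc1cc(OC)c(OC)cc1O | intermediate
4 | 2-allyl-5-methoxy-1,4-benzoquinone | C=CCC1=CC(=O)C(OC)=CC1=O | intermediate
5 | cyclopenta-1,3-diene (freshly cracked from the commercial dimer) | C1=CCC=C1 | starting material
6 | (1S,4R,4aS,8aR)-4a-allyl-7-methoxy-1,4,4a,8a-tetrahydro-1,4-methanonaphthalene-5,8-dione, endo | O=C1C=C(OC)C(=O)[C@@H]2[C@@H]3C=C[C@@H](C3)[C@]12CC=C | intermediate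
7 | (1S,4R,4aS,8S,8aR)-4a-allyl-8-ethynyl-8-hydroxy-7-methoxy-4,4a,8,8a-tetrahydro-1,4-methanonaphthalen-5(1H)-one (ethynyl cis to the ring-fusion H) | O=C1C=C(OC)[C@@](O)(C#C)[C@@H]2[C@@H]3C=C[C@@H](C3)[C@]12CC=C | intermediate
8 | (1S,4R,4aS,8S,8aR)-4a-allyl-8-ethynyl-7,8-dimethoxy-4,4a,8,8a-tetrahydro-1,4-methanonaphthalen-5(1H)-one | O=C1C=C(OC)[C@@](OC)(C#C)[C@@H]2[C@@H]3C=C[C@@H](C3)[C@]12CC=C | intermediate
9 | (S)-2-allyl-4-ethynyl-4,5-dimethoxycyclohexa-2,5-dien-1-one | C=CCC1=C[C@](OC)(C#C)C(OC)=CC1=O | intermediate
10 | 4-iodo-1,2-dimethoxybenzene | COc1ccc(I)cc1OC | starting material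
11 | (S)-2-allyl-4-[(E)-1-(3,4-dimethoxyphenyl)prop-1-en-2-yl]-4,5-dimethoxycyclohexa-2,5-dien-1-one | C=CCC1=C[C@](OC)(/C(C)=C/c2ccc(OC)c(OC)c2)C(OC)=CC1=O | target

**Step count and risks**
Total steps: 8. Longest linear sequence: 8 steps (1 → 11); compounds 5 and 10 enter as commercial partners.

Steps most likely to fail:

1. Step 8 (proposed new method). Methyl transfer to the aryl–Pd iodide may outrun alkyne insertion and give simple aryl–methyl coupling. The slow methyl transfer to the hindered alkenyl–Pd may also leave time for a second alkyne insertion, for vinyl-to-aryl 1,4-palladium migration or for protodepalladation, and the insertion regioselectivity may erode. Fallback with known chemistry, from 9 back to 11: copper-catalysed methylboration of the alkyne (B2pin2, MeI, CuCl/Xantphos, NaOt-Bu, THF, rt) should add boron to the terminal carbon and methyl to the internal carbon in a syn fashion, giving (S,E)-2-allyl-4,5-dimethoxy-4-[1-(4,4,5,5-tetramethyl-1,3,2-dioxaborolan-2-yl)prop-1-en-2-yl]cyclohexa-2,5-dien-1-one F1. Borylcupration of a terminal alkyne is expected to be faster than conjugate borylation of the hindered dienone. Suzuki–Miyaura coupling of this boronate with 10 (Pd(dppf)Cl2, K3PO4, THF–H2O, 40 °C) should then give 11 with retention of the alkene geometry.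

2. Step 4. Facial discrimination by the catalyst may be poor, because both quinone C=C bonds are trisubstituted and the Lewis acid can bind either carbonyl, so the enantiomeric purity of the whole series is at stake. Fallback, from 4 back to 6: the uncatalysed Diels–Alder reaction of 4 with 5 (toluene, 0 °C → rt) should give the racemic endo adduct rac-4a-allyl-7-methoxy-1,4,4a,8a-tetrahydro-1,4-methanonaphthalene-5,8-dione F2. Preparative SFC on a chiral stationary phase would deliver 6 for step 5, and the unwanted enantiomer ent-6 F3 can be cracked back to 4 and 5.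

3. Step 7. The propargylic ether and the dienone may fragment or rearrange in the hot zone before or after cycloreversion. Fallback without the temporary ring, from 4 back to 9: ethynylmagnesium bromide (THF, −78 °C) should add directly to the quinone carbonyl next to the C–OMe carbon (the other carbonyl is a vinylogous ester) to give racemic 2-allyl-4-ethynyl-4-hydroxy-5-methoxycyclohexa-2,5-dien-1-one F4. O-Methylation (MeI, Ag2O, MeCN, rt) would give racemic 2-allyl-4-ethynyl-4,5-dimethoxycyclohexa-2,5-dien-1-one F5. Preparative SFC on a chiral stationary phase would provide 9, with the unwanted enantiomer ent-9 F6 discarded.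

**Further compounds**
F1 | step 8 | (S,E)-2-allyl-4,5-dimethoxy-4-[1-(4,4,5,5-tetramethyl-1,3,2-dioxaborolan-2-yl)prop-1-en-2-yl]cyclohexa-2,5-dien-1-one | C=CCC1=C[C@](OC)(/C(C)=C/B2OC(C)(C)C(C)(C)O2)C(OC)=CC1=O
F2 | step 4 | racemic endo 4a-allyl-7-methoxy-1,4,4a,8a-tetrahydro-1,4-methanonaphthalene-5,8-dione (relative configuration as in 6) | O=C1C=C(OC)C(=O)C2C3C=CC(C3)C12CC=C
F3 | step 4 | (1R,4S,4aR,8aS)-4a-allyl-7-methoxy-1,4,4a,8a-tetrahydro-1,4-methanonaphthalene-5,8-dione (ent-6) | O=C1C=C(OC)C(=O)[C@H]2[C@H]3C=C[C@H](C3)[C@@]12CC=C
F4 | step 7 | racemic 2-allyl-4-ethynyl-4-hydroxy-5-methoxycyclohexa-2,5-dien-1-one | C=CCC1=CC(O)(C#C)C(OC)=CC1=O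
F5 | step 7 | racemic 2-allyl-4-ethynyl-4,5-dimethoxycyclohexa-2,5-dien-1-one | C=CCC1=CC(OC)(C#C)C(OC)=CC1=O
F6 | step 7 | (R)-2-allyl-4-ethynyl-4,5-dimethoxycyclohexa-2,5-dien-1-one (ent-9) | C=CCC1=C[C@@](OC)(C#C)C(OC)=CC1=O
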